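**Retrosynthetic overview**

- In the target (chroman-4-one numbering), ring A carbon C8 carries the stereogenic methine C1', which is β to the ester carbonyl and ortho to the C7 oxygen. Because C7–O can close a six-membered ring onto the ester carbon, the C8–C1' bond is cut back to phloroglucinol and (E)-hex-2-enal (iminium-catalysed Friedel–Crafts alkylation with lactol closure).
- The lactol is oxidised to the dihydrocoumarin, which ties up C7–O. The unhindered para oxygen (future C5–O) is masked as an isopropyl ether, C4a is propanoylated, and the pyranone ring is closed on the only free ortho oxygen (C8a–O).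
- End game on the chromone: C5–OH is unmasked and the lactone opened with methanol, O7 is converted to a reverse-prenyl ether, hydride is added asymmetrically to C2=C3 (cis C2/C3), and an aromatic Claisen shift places the prenyl group on C6.
- Ring order: lactol/lactone ring (step 1, temporary), pyranone ring (step 5), lactone opened (step 6).

Key step: step 1

Assumption: in step 9 whichever enantiomer of DTBM-SEGPHOS delivers hydride to the C2 face leading to (2R) is taken; the sense is to be fixed on 2,3-dimethylchromone as a model.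

**Route**

Step 1
Reactants: 1 phloroglucinol; 2 (E)-hex-2-enal
Product: 4 (4R)-5,7-dihydroxy-4-propylchroman-2-ol (lactol as both anomers), via hydroxy aldehyde 3 (not isolated)
Conditions: (S)-α,α-diphenylprolinol trimethylsilyl ether (20 mol%), PhCO2H (20 mol%), excess phloroglucinol, MeCN, 0 °C
Reagents that add atoms: none
Why: The secondary amine condenses with 2 to an (E,s-trans)-iminium ion, a ring carbon of 1 (all three are equivalent) adds to its β-carbon in a Friedel–Crafts-type conjugate addition, and hydrolysis of the resulting enamine frees aldehyde 3 and the catalyst. The closest known reaction is the iminium-catalysed Friedel–Crafts alkylation/hemiacetalisation of naphthols, sesamol and 3,5-dialkoxyphenols with enals. The lactol ring closes by 6-exo-trig attack of the ortho phenol oxygen on the aldehyde carbon. The C4 stereocentre is set by the catalyst: its diphenyl(silyloxy)methyl group covers one face of the iminium ion, so the arene should add to the open Re face of the β-carbon, which gives (R). The step needs C-alkylation at one ring carbon only and a slow uncatalysed addition; the threefold symmetry of 1, its use in excess and the low temperature should secure this.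

Step 2
Reactants: 4 (4R)-5,7-dihydroxy-4-propylchroman-2-ol
Product: 5 (4R)-5,7-dihydroxy-4-propylchroman-2-one
Conditions: 1,4-dimethyl-1,2,4-triazolium iodide (5 mol%), DBU (10 mol%), 3,3',5,5'-tetra-tert-butyldiphenoquinone (1.05 equiv), THF, rt
Reagents that add atoms: none
Why: Carbene-catalysed oxidative lactonisation: the carbene adds to the aldehyde carbon of the ring-opened tautomer of the lactol, the Breslow intermediate is oxidised by the quinone to an acyl azolium ion and the ortho phenol captures it, while the quinone is too weak an oxidant to attack the electron-rich resorcinol-type ring.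

Step 3
Reactants: 5 (4R)-5,7-dihydroxy-4-propylchroman-2-one
Product: 6 (4R)-5-hydroxy-7-(propan-2-yloxy)-4-propylchroman-2-one
Conditions: 2-bromopropane (1.1 equiv), K2CO3 (1.1 equiv), DMF, rt
Reagents that add atoms: 2-bromopropane, CC(C)Br
Why: Williamson etherification with a secondary halide should take the C7 phenoxide, which is flanked by two ring hydrogens, in preference to the C5 phenoxide, which is peri to the propyl-bearing C4.

Step 4
Reactants: 6 (4R)-5-hydroxy-7-(propan-2-yloxy)-4-propylchroman-2-one; 7 propanoyl chloride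
Product: 9 (4R)-5-hydroxy-6-propanoyl-7-(propan-2-yloxy)-4-propylchroman-2-one, via difluoroboron chelate 8 (not isolated)
Conditions: slight excess of propanoyl chloride, BF3·OEt2 (3 equiv), ClCH2CH2Cl, 60 °C; then H2O, THF, 50 °C
Reagents that add atoms: none
Why: Friedel–Crafts acylation of the activated ring should occur at C6, ortho to the free hydroxyl, as it does in 3,5-dialkoxyphenols under BF3 where the ortho-hydroxy ketone is trapped as its boron chelate (hydrolysed on work-up); the isopropyl ether and the lactone tolerate BF3.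

Step 5
Reactants: 9 (4R)-5-hydroxy-6-propanoyl-7-(propan-2-yloxy)-4-propylchroman-2-one; 10 acetic anhydride
Product: 13 (10R)-2,3-dimethyl-5-(propan-2-yloxy)-10-propyl-9,10-dihydro-4H,8H-pyrano[2,3-f]chromene-4,8-dione, via aryl acetate 11 (not isolated), via diketone 12 (not isolated)
Conditions: NaOAc, neat 10, 140 °C
Reagents that add atoms: none
Why: Kostanecki–Robinson chromone synthesis (O-acetylation, Baker–Venkataraman-type acyl transfer to the ketone α-carbon, cyclodehydration) must close on the C5 oxygen, because the other oxygen next to the ketone is the isopropyl ether, which fixes the pyranone on the oxygen ortho to the side chain.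

Step 6
Reactants: 13 (10R)-2,3-dimethyl-5-(propan-2-yloxy)-10-propyl-9,10-dihydro-4H,8H-pyrano[2,3-f]chromene-4,8-dione
Product: 15 methyl (3R)-3-(5,7-dihydroxy-2,3-dimethyl-4-oxo-4H-chromen-8-yl)hexanoate, via hydroxy lactone 14 (not isolated)
Conditions: BCl3 (3 equiv), CH2Cl2, −78 to 0 °C; then MeOH, 0 to 40 °C; NaHCO3 before concentration
Reagents that add atoms: methanol, CO
Why: Chelation-assisted Lewis acid cleavage removes the isopropyl ether peri to the chromone carbonyl, and the HCl formed on the methanol quench catalyses transesterification of the aryl lactone to the methyl ester, which frees the C7 hydroxyl.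

Step 7
Reactants: 15 methyl (3R)-3-(5,7-dihydroxy-2,3-dimethyl-4-oxo-4H-chromen-8-yl)hexanoate; 16 3-chloro-3-methylbut-1-yne
Product: 17 methyl (3R)-3-[5-hydroxy-2,3-dimethyl-7-(2-methylbut-3-yn-2-yloxy)-4-oxo-4H-chromen-8-yl]hexanoate
Conditions: moderate excess of the propargylic chloride, CuCl2 (1 mol%), DBU (1.3 equiv), MeCN, 0 °C
Reagents that add atoms: none
Why: Copper-catalysed propargylic etherification (through a copper acetylide/allenylidene species) should alkylate only the C7 phenoxide, because the C5 hydroxyl is hydrogen-bonded to the C4 carbonyl and stays unreactive; no epimerisable centre is present at this stage.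

Step 8
Reactants: 17 methyl (3R)-3-[5-hydroxy-2,3-dimethyl-7-(2-methylbut-3-yn-2-yloxy)-4-oxo-4H-chromen-8-yl]hexanoate
Product: 18 methyl (3R)-3-[5-hydroxy-2,3-dimethyl-7-(2-methylbut-3-en-2-yloxy)-4-oxo-4H-chromen-8-yl]hexanoate
Conditions: H2 (1 atm), Pd/CaCO3 poisoned with Pb(OAc)2, quinoline, EtOAc, rt
Reagents that add atoms: none
Why: Lindlar semihydrogenation reduces the terminal alkyne to the alkene and should leave the tetrasubstituted, conjugated C2=C3 bond of the chromone untouched.

Step 9
Reactants: 18 methyl (3R)-3-[5-hydroxy-2,3-dimethyl-7-(2-methylbut-3-en-2-yloxy)-4-oxo-4H-chromen-8-yl]hexanoate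
Product: 19 methyl (3R)-3-[(2R,3S)-5-hydroxy-2,3-dimethyl-7-(2-methylbut-3-en-2-yloxy)-4-oxochroman-8-yl]hexanoate
Conditions: Cu(OAc)2 (5 mol%), DTBM-SEGPHOS (5.5 mol%, the enantiomer that furnishes 2R), HSiMe(OMe)2 (4 equiv), t-BuOH (2 equiv), toluene, 0 °C; aq. NH4Cl work-up at 0 °C
Reagents that add atoms: none
Why: Proposed new method: asymmetric copper hydride 1,4-reduction is known for 2-monosubstituted chromones and β,β-disubstituted cyclic enones but not for a 2,3-dialkylchromone with a tetrasubstituted C2=C3 bond; the ligated copper hydride should deliver hydride to C2 on the face fixed by the ligand (giving 2R), and tert-butanol should protonate the copper enolate at C3 anti to the pseudoaxial C2 methyl, giving the cis (3S) ketone under kinetic control, while the ester, the terminal alkene and the chelated phenol (covered by excess silane) are expected to be spared at low temperature.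

Step 10
Reactants: 19 methyl (3R)-3-[(2R,3S)-5-hydroxy-2,3-dimethyl-7-(2-methylbut-3-en-2-yloxy)-4-oxochroman-8-yl]hexanoate
Product: 21 methyl (3R)-3-[(2R,3S)-5,7-dihydroxy-2,3-dimethyl-6-(3-methylbut-2-en-1-yl)-4-oxochroman-8-yl]hexanoate (CNP0068017.1), via dienone 20 (not isolated)
Conditions: toluene (degassed), 110 °C, sealed tube
Reagents that add atoms: none
Why: Aromatic Claisen rearrangement ([3,3]) of the 1,1-dimethylallyl ether can rearomatise only through C6, because C8 is substituted, so the group arrives as a normal prenyl unit between the two hydroxyls under neutral conditions that should not disturb the cis C2/C3 centres.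

**Compound list**

1 | phloroglucinol | Oc1cc(O)cc(O)c1 | starting material
2 | (E)-hex-2-enal | CCC/C=C/C=O | starting material
3 | (3R)-3-(2,4,6-trihydroxyphenyl)hexanal | CCC[C@H](CC=O)c1c(O)cc(O)cc1O | intermediate (not isolated)
4 | (4R)-5,7-dihydroxy-4-propylchroman-2-ol (both anomers) | CCC[C@@H]1CC(O)Oc2cc(O)cc(O)c12 | intermediate
5 | (4R)-5,7-dihydroxy-4-propylchroman-2-one | CCC[C@@H]1CC(=O)Oc2cc(O)cc(O)c12 | intermediate
6 | (4R)-5-hydroxy-7-(propan-2-yloxy)-4-propylchroman-2-one | CCC[C@@H]1CC(=O)Oc2cc(OC(C)C)cc(O)c12 | intermediate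
7 | propanoyl chloride | CCC(Cl)=O | starting material
8 | difluoroboron chelate of 9 (boron bridging the C5 oxygen and the ketone oxygen) | CCC[C@@H]1CC(=O)Oc2cc(OC(C)C)c3C(CC)=[O+][B-](F)(F)Oc3c12 | intermediate (not isolated)
9 | (4R)-5-hydroxy-6-propanoyl-7-(propan-2-yloxy)-4-propylchroman-2-one | CCC[C@@H]1CC(=O)Oc2cc(OC(C)C)c(C(=O)CC)c(O)c12 | intermediate
10 | acetic anhydride | CC(=O)OC(C)=O | starting material
11 | (4R)-2-oxo-6-propanoyl-7-(propan-2-yloxy)-4-propylchroman-5-yl acetate | CCC[C@@H]1CC(=O)Oc2cc(OC(C)C)c(C(=O)CC)c(OC(C)=O)c12 | intermediate (not isolated)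
12 | (4R)-5-hydroxy-6-(2-methyl-3-oxobutanoyl)-7-(propan-2-yloxy)-4-propylchroman-2-one | CCC[C@@H]1CC(=O)Oc2cc(OC(C)C)c(C(=O)C(C)C(C)=O)c(O)c12 | intermediate (not isolated)
13 | (10R)-2,3-dimethyl-5-(propan-2-yloxy)-10-propyl-9,10-dihydro-4H,8H-pyrano[2,3-f]chromene-4,8-dione (chromone fused to the dihydrocoumarin) | CCC[C@@H]1CC(=O)Oc2cc(OC(C)C)c3c(c12)OC(C)=C(C)C3=O | intermediate
14 | (10R)-5-hydroxy-2,3-dimethyl-10-propyl-9,10-dihydro-4H,8H-pyrano[2,3-f]chromene-4,8-dione | CCC[C@@H]1CC(=O)Oc2cc(O)c3c(c12)OC(C)=C(C)C3=O | intermediate (not isolated)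
15 | methyl (3R)-3-(5,7-dihydroxy-2,3-dimethyl-4-oxo-4H-chromen-8-yl)hexanoate | CCC[C@H](CC(=O)OC)c1c(O)cc(O)c2c1OC(C)=C(C)C2=O | intermediate
16 | 3-chloro-3-methylbut-1-yne | CC(C)(Cl)C#C | starting material
17 | methyl (3R)-3-[5-hydroxy-2,3-dimethyl-7-(2-methylbut-3-yn-2-yloxy)-4-oxo-4H-chromen-8-yl]hexanoate | CCC[C@H](CC(=O)OC)c1c(OC(C)(C)C#C)cc(O)c2c1OC(C)=C(C)C2=O | intermediate
18 | methyl (3R)-3-[5-hydroxy-2,3-dimethyl-7-(2-methylbut-3-en-2-yloxy)-4-oxo-4H-chromen-8-yl]hexanoate | CCC[C@H](CC(=O)OC)c1c(OC(C)(C)C=C)cc(O)c2c1OC(C)=C(C)C2=O | intermediate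
19 | methyl (3R)-3-[(2R,3S)-5-hydroxy-2,3-dimethyl-7-(2-methylbut-3-en-2-yloxy)-4-oxochroman-8-yl]hexanoate | CCC[C@H](CC(=O)OC)c1c(OC(C)(C)C=C)cc(O)c2c1O[C@H](C)[C@H](C)C2=O | intermediate
20 | methyl (3R)-3-[(2R,3S)-5-hydroxy-2,3-dimethyl-6-(3-methylbut-2-en-1-yl)-4,7-dioxo-3,4,6,7-tetrahydro-2H-chromen-8-yl]hexanoate (Claisen dienone) | CCC[C@H](CC(=O)OC)C1=C2O[C@H](C)[C@H](C)C(=O)C2=C(O)C(CC=C(C)C)C1=O | intermediate (not isolated)
21 | methyl (3R)-3-[(2R,3S)-5,7-dihydroxy-2,3-dimethyl-6-(3-methylbut-2-en-1-yl)-4-oxochroman-8-yl]hexanoate | CCC[C@H](CC(=O)OC)c1c(O)c(CC=C(C)C)c(O)c2c1O[C@H](C)[C@H](C)C2=O | target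

**Step count and risks**

Total steps: 10. Longest linear sequence: 10 steps (1 to 21).

Steps most likely to fail:

Step 9 (proposed new method). Hydride transfer to the fully substituted C2 may be slow, it may be poorly face-selective, the cis relationship may be lost by enolisation at C3, or the ketone or the terminal alkene may be reduced as well. The fallback sets out from 15 and uses known chemistry. Hydrogenation over Pd/C (H2, EtOAc) adds both hydrogens to one face of C2=C3 and should give the two cis chromanones: methyl (3R)-3-[(2R,3S)-5,7-dihydroxy-2,3-dimethyl-4-oxochroman-8-yl]hexanoate F1 and methyl (3R)-3-[(2S,3R)-5,7-dihydroxy-2,3-dimethyl-4-oxochroman-8-yl]hexanoate F2, which are separated by chromatography. F1 is then etherified at the free C7 hydroxyl under neutral Tsuji–Trost conditions, with Pd(PPh3)4 in THF at 0 °C and methyl 2-methylbut-3-en-2-yl carbonate F3 (made from commercial 2-methylbut-3-en-2-ol and methyl chloroformate). This gives 19 and rejoins the route before step 10; steps 7 to 9 are not needed.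

Step 1. Phloroglucinol may be alkylated more than once, and the uncatalysed addition (or poor solubility of 1) may erode the enantiomeric purity. The fallback sets out from 1 and builds the same skeleton by a Pechmann condensation. Commercial ethyl 3-oxohexanoate and 1 in H2SO4 at rt should give 5,7-dihydroxy-4-propyl-2H-chromen-2-one F4. Hydrogenation of its C3=C4 bond (H2, Pd/C, AcOH, 50 °C) gives racemic 5,7-dihydroxy-4-propylchroman-2-one F5. Preparative chromatography on a chiral stationary phase separates the (4R)-lactone from (4S)-5,7-dihydroxy-4-propylchroman-2-one F6. The route is rejoined at 5, and steps 1 and 2 are skipped.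

Step 3. The two phenols may not be told apart well enough, giving the wrong mono-ether and the bis-ether. The fallback sets out from 5 and replaces alkylation-based discrimination by a bulky silyl group and an O-acyl/Fries sequence. Silylation with iPr3SiCl and imidazole takes the unhindered phenol and gives (4R)-5-hydroxy-4-propyl-7-[tri(propan-2-yl)silyloxy]chroman-2-one F7. Propanoyl chloride, Et3N and DMAP acylate the remaining hindered phenol to (4R)-2-oxo-4-propyl-7-[tri(propan-2-yl)silyloxy]chroman-5-yl propanoate F8. HF·pyridine removes the silyl group to give (4R)-7-hydroxy-2-oxo-4-propylchroman-5-yl propanoate F9. Mitsunobu etherification with propan-2-ol (PPh3, DIAD) gives (4R)-2-oxo-7-(propan-2-yloxy)-4-propylchroman-5-yl propanoate F10. Fries rearrangement with BF3·OEt2 moves the propanoyl group to C6 through chelate 8 and, after hydrolysis, rejoins the route at 9.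

**Further compounds**

F1 | step 9 | methyl (3R)-3-[(2R,3S)-5,7-dihydroxy-2,3-dimethyl-4-oxochroman-8-yl]hexanoate | CCC[C@H](CC(=O)OC)c1c(O)cc(O)c2c1O[C@H](C)[C@H](C)C2=O
F2 | step 9 | methyl (3R)-3-[(2S,3R)-5,7-dihydroxy-2,3-dimethyl-4-oxochroman-8-yl]hexanoate | CCC[C@H](CC(=O)OC)c1c(O)cc(O)c2c1O[C@@H](C)[C@@H](C)C2=O
F3 | step 9 | methyl 2-methylbut-3-en-2-yl carbonate | COC(=O)OC(C)(C)C=C
F4 | step 1 | 5,7-dihydroxy-4-propyl-2H-chromen-2-one | CCCc1cc(=O)oc2cc(O)cc(O)c12
F5 | step 1 | racemic 5,7-dihydroxy-4-propylchroman-2-one | CCCC1CC(=O)Oc2cc(O)cc(O)c12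
F6 | step 1 | (4S)-5,7-dihydroxy-4-propylchroman-2-one | CCC[C@H]1CC(=O)Oc2cc(O)cc(O)c12
F7 | step 3 | (4R)-5-hydroxy-4-propyl-7-[tri(propan-2-yl)silyloxy]chroman-2-one | CCC[C@@H]1CC(=O)Oc2cc(O[Si](C(C)C)(C(C)C)C(C)C)cc(O)c12
F8 | step 3 | (4R)-2-oxo-4-propyl-7-[tri(propan-2-yl)silyloxy]chroman-5-yl propanoate | CCC[C@@H]1CC(=O)Oc2cc(O[Si](C(C)C)(C(C)C)C(C)C)cc(OC(=O)CC)c12
F9 | step 3 | (4R)-7-hydroxy-2-oxo-4-propylchroman-5-yl propanoate | CCC[C@@H]1CC(=O)Oc2cc(O)cc(OC(=O)CC)c12
F10 | step 3 | (4R)-2-oxo-7-(propan-2-yloxy)-4-propylchroman-5-yl propanoate | CCC[C@@H]1CC(=O)Oc2cc(OC(C)C)cc(OC(=O)CC)c12
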